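**Retrosynthetic overview**

1. Numbering: ketone C1, cis alkene C2=C3, methyl-bearing C4, C5, lactone carbinol C6, fusion carbon C7, ester carbinols C8 and C9, tertiary carbinol C10; lactone carbons C11 and C12, exocyclic C13. The route rests on the C6–C7 bond, which is shared by the ten-membered carbocycle and the five-membered alpha-methylene lactone and carries the trans C6/C7 stereocentres beside the C11(=C13)–C12 acrylate unit.
2. Last come the two crotonates on C8 and C9 and removal of acetonide and silyl ether. Before that, C6–C7 and O–C12 are cut together, giving the open-chain C6 aldehyde with a (Z)-2-(bromomethyl)enoate on C7 (26). CrCl2 closes the carbocycle first and the lactone second, in one flask.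
3. 26 comes from a C7 aldehyde and methyl acrylate (Baylis–Hillman, then SN2' bromination). The C1–C2 bond comes from addition of the C2–C6 alkynyllithium to a C1 aldehyde, and Lindlar reduction gives the cis alkene. The C1 ketone and the C6 aldehyde are released together at the end.
4. C7–C10 come from L-tartrate acetonide 1. C8 and C9 are used as such, C10 is set by chelation-controlled vinyl addition to the C10 methyl ketone, the vinyl group becomes C1 by ozonolysis, and the second ester is kept as the latent C7 aldehyde.
5. C4 comes from (R)-but-3-yn-2-ol by SN2 inversion with malonate.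

Key step: step 18

Remark: atoms are numbered C1–C13 as above throughout. The carbinol epimers at C1 (from step 11) and at C7 (from step 14) are carried as mixtures, because both centres lose their configuration later (steps 17 and 15).

**Route**

Step 1
Reactants: 1 dimethyl 2,3-O-isopropylidene-L-tartrate
Product: 2 (4R,5R)-5-(methoxycarbonyl)-2,2-dimethyl-1,3-dioxolane-4-carboxylic acid
Conditions: KOH (1.0 equiv), MeOH, 0 °C to rt; then aq. HCl to pH 2
Reagents that add atoms: potassium hydroxide, [K+].[OH-]
Why: Saponification of one of the two equivalent esters of the C2-symmetric diester should stop at the monoacid, because the carboxylate formed slows attack on the second ester, and no stereocentre is touched.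

Step 2
Reactants: 2 monoacid
Product: 4 methyl (4R,5R)-5-acetyl-2,2-dimethyl-1,3-dioxolane-4-carboxylate, via acid chloride 3 (not isolated)
Conditions: (COCl)2, cat. DMF, CH2Cl2, 0 °C to rt, evaporate; then Me2CuLi (from MeLi and CuI), Et2O, −78 °C
Reagents that add atoms: lithium dimethylcuprate, [Li+].C[Cu-]C
Why: Acylation of a Gilman cuprate by the acid chloride should stop at the methyl ketone (C10) and leave the methyl ester alone, since lithium dialkylcuprates do not add to ketones or esters at −78 °C.

Step 3
Reactants: 4 methyl ketone
Product: 5 methyl (4R,5R)-5-[(2R)-2-hydroxybut-3-en-2-yl]-2,2-dimethyl-1,3-dioxolane-4-carboxylate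
Conditions: MgBr2·OEt2, CH2Cl2, −78 °C; then CH2=CHMgBr (THF), −78 °C; aq. NH4Cl
Reagents that add atoms: vinylmagnesium bromide, C=C[Mg]Br
Why: In this chelation-controlled Grignard addition (Cram chelate model) magnesium bridges the ketone oxygen and the dioxolane oxygen on C9, so the vinyl group should add from the face of the small C9 hydrogen and set C10 with methyl, oxygen and C9 arranged as in the target, while the ketone reacts far faster than the C7 ester.

Step 4
Reactants: 5 tertiary allylic alcohol
Product: 6 methyl (4R,5R)-2,2-dimethyl-5-[(2R)-2-(triethylsilyloxy)but-3-en-2-yl]-1,3-dioxolane-4-carboxylate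
Conditions: TESOTf, 2,6-lutidine, CH2Cl2, −78 to 0 °C
Reagents that add atoms: triethylsilyl trifluoromethanesulfonate, CC[Si](CC)(CC)OS(=O)(=O)C(F)(F)F
Why: A silyl triflate with a hindered pyridine base silylates tertiary alcohols (silyl ether formation), and the buffered medium leaves acetonide and ester intact.

Step 5
Reactants: 6 vinyl silyl ether
Product: 8 methyl (4R,5R)-2,2-dimethyl-5-[(2S)-1-oxo-2-(triethylsilyloxy)propan-2-yl]-1,3-dioxolane-4-carboxylate, via ozonide 7 (not isolated)
Conditions: O3, CH2Cl2, −78 °C; then PPh3, −78 °C to rt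
Reagents that add atoms: ozone, [O-][O+]=O
Why: Ozonolysis with reductive work-up cleaves the only alkene to the C1 aldehyde, whose alpha carbon C10 is quaternary and cannot epimerize.

Step 6
Reactants: 9 (R)-but-3-yn-2-ol
Product: 10 (R)-but-3-yn-2-yl methanesulfonate
Conditions: MsCl, Et3N, CH2Cl2, −78 to 0 °C
Reagents that add atoms: methanesulfonyl chloride, CS(=O)(=O)Cl
Why: Sulfonylation takes place at oxygen, so the carbinol carbon keeps its configuration and becomes a good leaving-group centre.

Step 7
Reactants: 10 (R)-but-3-yn-2-yl methanesulfonate; 11 dimethyl malonate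
Product: 13 dimethyl 2-[(2R)-but-3-yn-2-yl]propanedioate, via sodium dimethyl malonate 12 (not isolated)
Conditions: NaH, 11 (2 equiv), THF/DMF, 0 °C; then 10, 60 °C
Reagents that add atoms: none
Why: SN2 alkylation of the soft malonate anion by the secondary propargylic mesylate should proceed with inversion and so set the methyl-bearing C4 centre, with excess malonate suppressing double alkylation.

Step 8
Reactants: 13 alkylated malonate
Product: 14 methyl (3R)-3-methylpent-4-ynoate
Conditions: LiCl, H2O, DMSO, 150 °C
Reagents that add atoms: none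
Why: Krapcho dealkoxycarbonylation (chloride attack on the methyl group, loss of CO2, protonation) removes one ester under nearly neutral conditions that leave the terminal alkyne and the non-acidic C4 centre untouched.

Step 9
Reactants: 14 methyl (3R)-3-methylpent-4-ynoate
Product: 15 (3R)-3-methylpent-4-yn-1-ol
Conditions: LiAlH4, Et2O, 0 °C; aqueous work-up
Reagents that add atoms: none
Why: Hydride reduction of the ester gives the primary alcohol (C6–OH), and an isolated alkyne is not reduced at 0 °C.

Step 10
Reactants: 15 (3R)-3-methylpent-4-yn-1-ol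
Product: 16 triethyl{[(3R)-3-methylpent-4-yn-1-yl]oxy}silane
Conditions: TESCl, imidazole, CH2Cl2, 0 °C to rt
Reagents that add atoms: chlorotriethylsilane, CC[Si](CC)(CC)Cl
Why: Standard silyl ether formation on a primary alcohol gives a C6 protecting group that later leaves under the same mild acid as the C1 silyl ether.

Step 11
Reactants: 8 C1 aldehyde; 16 silyl-protected alkyne
Product: 19 propargylic tris(triethylsilyl) ether (C1–O, C6–O and C10–O silylated; C2≡C3; C7 methyl ester; C1 epimers), via lithium acetylide 17 (not isolated), via lithium alkoxide 18 (not isolated)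
Conditions: 16, n-BuLi, THF, −78 °C; then 8, −78 °C; then TESOTf, −78 to −40 °C
Reagents that add atoms: triethylsilyl trifluoromethanesulfonate, CC[Si](CC)(CC)OS(=O)(=O)C(F)(F)F
Why: Lithium acetylide 1,2-addition to the aldehyde is much faster than attack on the methyl ester at −78 °C, and silyl trapping of the alkoxide forestalls lactonization onto the C7 ester and makes any silyl shift between the C10 and C1 oxygens inconsequential, while the unselective C1 carbinol is cleared by oxidation in step 17.

Step 12
Reactants: 19 propargylic tris(triethylsilyl) ether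
Product: 20 cis-allylic tris(triethylsilyl) ether (cis C2=C3; C7 methyl ester)
Conditions: H2 (1 atm), Pd/CaCO3 poisoned with Pb(OAc)2 (Lindlar catalyst), quinoline, EtOAc, rt
Reagents that add atoms: none
Why: Lindlar semihydrogenation delivers both hydrogens to one face of the alkyne and should give the cis C2=C3 alkene, and it is placed before any acrylate or allylic bromide is present.

Step 13
Reactants: 20 cis-allylic tris(triethylsilyl) ether
Product: 21 C7 aldehyde (ester of 20 reduced to CHO)
Conditions: i-Bu2AlH (1.1 equiv), CH2Cl2, −78 °C; MeOH, then aq. potassium sodium tartrate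
Reagents that add atoms: none
Why: Partial reduction of the alpha-alkoxy methyl ester should stop at the aldehyde because the chelated aluminium hemiacetal survives at −78 °C until work-up, and C8 stays in the favoured trans-dioxolane arrangement.

Step 14
Reactants: 21 C7 aldehyde; 22 methyl acrylate
Product: 23 Baylis–Hillman adduct (C7 carbinol bearing the C11(=C13H2)–CO2Me unit; C7 epimers)
Conditions: DABCO (1.0 equiv), 22 (neat, excess), rt, several days
Reagents that add atoms: none
Why: In the Morita–Baylis–Hillman reaction the DABCO-derived acrylate enolate adds to the activated alpha-alkoxy aldehyde and the amine is then eliminated; no enone is present yet for the amine to isomerize, and the unselective C7 carbinol is cleared in step 15.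

Step 15
Reactants: 23 Baylis–Hillman adduct
Product: 24 (Z)-2-(bromomethyl)enoate (C7=C11, C13 bromide, ester trans to the C8 chain; three silyl ethers and acetonide retained)
Conditions: NBS, Me2S, CH2Cl2, 0 °C; then 23, 0 °C to rt
Reagents that add atoms: N-bromosuccinimide, O=C1CCC(=O)N1Br
Why: In this Corey–Kim-type bromination of a Baylis–Hillman alcohol, bromide attacks the alkoxysulfonium salt at C13 with allylic transposition (SN2') to give the more stable (Z)-2-(bromomethyl)enoate, and the acid-free medium spares silyl ethers and acetonide.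

Step 16
Reactants: 24 (Z)-2-(bromomethyl)enoate
Product: 25 C1,C6-diol (C10 silyl ether, acetonide and allylic bromide retained)
Conditions: pyridinium p-toluenesulfonate (0.2 equiv), MeOH/CH2Cl2 (1:1), 0 °C to rt, stopped when the C1 ether is gone; crude product used at once
Reagents that add atoms: none
Why: Acid-catalysed methanolysis of silyl ethers is governed by steric access to silicon, so the primary C6 and secondary C1 triethylsilyl ethers should be cleaved while the tertiary C10 ether, the acetonide and the allylic bromide remain.

Step 17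
Reactants: 25 C1,C6-diol
Product: 26 open-chain keto aldehyde (C6 aldehyde, cis C2=C3 enone with C1 ketone, C10 triethylsilyl ether, C8/C9 acetonide, (Z)-2-(bromomethyl)enoate at C7; 4R,8S,9R,10S)
Conditions: Dess–Martin periodinane (3 equiv), NaHCO3, CH2Cl2, 0 °C to rt
Reagents that add atoms: none
Why: Dess–Martin oxidation converts the allylic C1 carbinol to the cis-enone and the primary C6 alcohol to the aldehyde in one operation, under buffered non-nucleophilic conditions that should preserve the cis geometry and the allylic bromide.

Step 18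
Reactants: 26 open-chain keto aldehyde
Product: 29 protected macrocycle (ten-membered carbocycle fused to the alpha-methylene lactone; C8/C9 acetonide, C10 triethylsilyl ether; 4R,6R,7S,8S,9R,10S), via allylchromium dichloride 27 (not isolated), via chromium alkoxide 28 (not isolated)
Conditions: CrCl2 (8 equiv), THF/DMF (4:1), rt, 26 added by syringe pump to about 0.003 M, then 12 h; aqueous work-up
Reagents that add atoms: none
Why: CrCl2 (divalent chromium) reduces the C13 allylic bromide in two one-electron steps to the trivalent allylchromium 27, which adds to the C6 aldehyde through a closed six-membered chair (Cr–C13–C11=C7/C6=O) with bonding at the gamma carbon C7 and transposition of the alkene to C11=C13; this is the Nozaki–Hiyama allylation in its intramolecular form, known for ten-membered carbocycles built from 2-(bromomethyl)acrylate aldehydes. The ten-membered ring closes in this SE2' addition with the allyl unit C13–C11 left outside the new ring, and the lactone then closes by 5-exo-trig acyl substitution of the C6 chromium alkoxide 28 on the C12 methyl ester with loss of methoxide. C7 is set by C8: allylic 1,3-strain holds H8 in the plane of the C7=C11 bond, O8 and C9 then lie on opposite faces, and the tethered aldehyde should bond to C7 on the face anti to C9, which lets the segment C6–C7–C8–C9–C10 stay extended as the trans-dioxolane demands and corresponds to 7S. C6 is set by the chair: the allylchromium equilibrates its C7=C11 geometry by 1,3-metal shift, and closure through the chair that holds the C5 and C8 chain ends both equatorial gives the anti adduct (6R), which is the one that lactonizes to the trans-fused lactone. The step needs anti topicity, aldehyde-over-ketone selectivity and cyclization over oligomerization: the cis C2=C3 enone, the trans-dioxolane and the quaternary C10 turn the chain so that C6 and C7 meet, addition of C7 to the C1 ketone would require a five-membered ring trans-fused to the dioxolane and is shut off, the organochromium leaves ketone, esters and silyl ether alone, and slow addition at high dilution disfavours intermolecular coupling.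

Step 19
Reactants: 29 protected macrocycle
Product: 30 macrocyclic triol (free hydroxyls at C8, C9 and C10; all centres arranged as in the target)
Conditions: TFA, H2O, THF, 0 °C to rt
Reagents that add atoms: none
Why: Aqueous acid hydrolyses the isopropylidene acetal and the tertiary silyl ether (acetal hydrolysis and protodesilylation) while lactone, exocyclic methylene and cis-enone are stable to acid, and any hydroxy ester left from step 18 would lactonize here.

Step 20
Reactants: 30 macrocyclic triol
Product: 31 CNP0223772.1 (target)
Conditions: (E)-crotonic anhydride (3 equiv), DMAP (0.2 equiv), pyridine, CH2Cl2, 0 °C to rt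
Reagents that add atoms: (E)-crotonic anhydride, C/C=C/C(=O)OC(=O)/C=C/C
Why: DMAP-catalysed acyl transfer should esterify the two secondary hydroxyls at C8 and C9 while the tertiary C10 hydroxyl next to the ketone is too hindered to react, and the anhydride with pyridine avoids the ketene pathway that would deconjugate the crotonyl group.

**Compound list**

1 | dimethyl 2,3-O-isopropylidene-L-tartrate, (4R,5R) | COC(=O)[C@@H]1OC(C)(C)O[C@H]1C(=O)OC | starting material
2 | (4R,5R)-5-(methoxycarbonyl)-2,2-dimethyl-1,3-dioxolane-4-carboxylic acid | OC(=O)[C@@H]1OC(C)(C)O[C@H]1C(=O)OC | intermediate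
3 | methyl (4R,5R)-5-(chlorocarbonyl)-2,2-dimethyl-1,3-dioxolane-4-carboxylate (not isolated) | ClC(=O)[C@@H]1OC(C)(C)O[C@H]1C(=O)OC | intermediate
4 | methyl (4R,5R)-5-acetyl-2,2-dimethyl-1,3-dioxolane-4-carboxylate | CC(=O)[C@@H]1OC(C)(C)O[C@H]1C(=O)OC | intermediate
5 | methyl (4R,5R)-5-[(2R)-2-hydroxybut-3-en-2-yl]-2,2-dimethyl-1,3-dioxolane-4-carboxylate | C=C[C@@](C)(O)[C@@H]1OC(C)(C)O[C@H]1C(=O)OC | intermediate
6 | methyl (4R,5R)-2,2-dimethyl-5-[(2R)-2-(triethylsilyloxy)but-3-en-2-yl]-1,3-dioxolane-4-carboxylate | C=C[C@@](C)(O[Si](CC)(CC)CC)[C@@H]1OC(C)(C)O[C@H]1C(=O)OC | intermediate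
7 | ozonide of 6 (1,2,4-trioxolane on the former vinyl group; not isolated) | C1OOC(O1)[C@@](C)(O[Si](CC)(CC)CC)[C@@H]2OC(C)(C)O[C@H]2C(=O)OC | intermediate
8 | methyl (4R,5R)-2,2-dimethyl-5-[(2S)-1-oxo-2-(triethylsilyloxy)propan-2-yl]-1,3-dioxolane-4-carboxylate (C1 aldehyde) | O=C[C@@](C)(O[Si](CC)(CC)CC)[C@@H]1OC(C)(C)O[C@H]1C(=O)OC | intermediate
9 | (R)-but-3-yn-2-ol | C#C[C@@H](C)O | starting material
10 | (R)-but-3-yn-2-yl methanesulfonate | C#C[C@@H](C)OS(C)(=O)=O | intermediate
11 | dimethyl malonate | COC(=O)CC(=O)OC | starting material
12 | sodium dimethyl malonate (not isolated) | COC(=O)[CH-]C(=O)OC.[Na+] | intermediate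
13 | dimethyl 2-[(2R)-but-3-yn-2-yl]propanedioate | C#C[C@H](C)C(C(=O)OC)C(=O)OC | intermediate
14 | methyl (3R)-3-methylpent-4-ynoate | C#C[C@H](C)CC(=O)OC | intermediate
15 | (3R)-3-methylpent-4-yn-1-ol | C#C[C@H](C)CCO | intermediate
16 | triethyl{[(3R)-3-methylpent-4-yn-1-yl]oxy}silane | C#C[C@H](C)CCO[Si](CC)(CC)CC | intermediate
17 | lithium acetylide of 16 (not isolated) | [Li]C#C[C@H](C)CCO[Si](CC)(CC)CC | intermediate
18 | lithium C1 alkoxide from 8 and 17 (C1 epimers; not isolated) | [Li]OC(C#C[C@H](C)CCO[Si](CC)(CC)CC)[C@@](C)(O[Si](CC)(CC)CC)[C@@H]1OC(C)(C)O[C@H]1C(=O)OC | intermediate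
19 | propargylic tris(triethylsilyl) ether: C1–O, C6–O and C10–O silylated, C2≡C3, C8/C9 acetonide, C7 methyl ester; C4, C8, C9, C10 as in the target, C1 epimers | CC[Si](CC)(CC)OC(C#C[C@H](C)CCO[Si](CC)(CC)CC)[C@@](C)(O[Si](CC)(CC)CC)[C@@H]1OC(C)(C)O[C@H]1C(=O)OC | intermediate
20 | cis-allylic tris(triethylsilyl) ether: as 19 with cis C2=C3 | CC[Si](CC)(CC)OC(/C=C\[C@H](C)CCO[Si](CC)(CC)CC)[C@@](C)(O[Si](CC)(CC)CC)[C@@H]1OC(C)(C)O[C@H]1C(=O)OC | intermediate
21 | C7 aldehyde: as 20 with the ester reduced to CHO | CC[Si](CC)(CC)OC(/C=C\[C@H](C)CCO[Si](CC)(CC)CC)[C@@](C)(O[Si](CC)(CC)CC)[C@@H]1OC(C)(C)O[C@H]1C=O | intermediate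
22 | methyl acrylate | C=CC(=O)OC | starting material
23 | Baylis–Hillman adduct: C7 carbinol bearing C11(=C13H2)–CO2Me (C1 and C7 epimers) | CC[Si](CC)(CC)OC(/C=C\[C@H](C)CCO[Si](CC)(CC)CC)[C@@](C)(O[Si](CC)(CC)CC)[C@@H]1OC(C)(C)O[C@H]1C(O)C(=C)C(=O)OC | intermediate
24 | (Z)-2-(bromomethyl)enoate with three silyl ethers (C1 epimers) | CC[Si](CC)(CC)OC(/C=C\[C@H](C)CCO[Si](CC)(CC)CC)[C@@](C)(O[Si](CC)(CC)CC)[C@@H]1OC(C)(C)O[C@H]1/C=C(\CBr)C(=O)OC | intermediate
25 | C1,C6-diol with C10 triethylsilyl ether, C8/C9 acetonide and (Z)-2-(bromomethyl)enoate (C1 epimers) | OCC[C@@H](C)/C=C\C(O)[C@@](C)(O[Si](CC)(CC)CC)[C@@H]1OC(C)(C)O[C@H]1/C=C(\CBr)C(=O)OC | intermediate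
26 | open-chain keto aldehyde (cyclization precursor): C6 aldehyde, cis-enone, C10 triethylsilyl ether, C8/C9 acetonide, (Z)-2-(bromomethyl)enoate at C7; 4R,8S,9R,10S | O=CC[C@@H](C)/C=C\C(=O)[C@@](C)(O[Si](CC)(CC)CC)[C@@H]1OC(C)(C)O[C@H]1/C=C(\CBr)C(=O)OC | intermediate
27 | allylchromium dichloride from 26 (trivalent chromium on C13; not isolated) | O=CC[C@@H](C)/C=C\C(=O)[C@@](C)(O[Si](CC)(CC)CC)[C@@H]1OC(C)(C)O[C@H]1/C=C(\C[Cr](Cl)Cl)C(=O)OC | intermediate
28 | ten-membered carbocycle as C6 chromium alkoxide with the C12 methyl ester still open (not isolated) | C=C(C(=O)OC)[C@H]1[C@H](O[Cr](Cl)Cl)C[C@@H](C)/C=C\C(=O)[C@@](C)(O[Si](CC)(CC)CC)[C@H](OC(C)(C)O2)[C@H]12 | intermediate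
29 | protected macrocycle: ten-membered carbocycle with trans-fused alpha-methylene lactone, C8/C9 acetonide, C10 triethylsilyl ether; 4R,6R,7S,8S,9R,10S | C=C1C(=O)O[C@@H]2C[C@@H](C)/C=C\C(=O)[C@@](C)(O[Si](CC)(CC)CC)[C@H](OC(C)(C)O4)[C@@H]4[C@@H]12 | intermediate
30 | macrocyclic triol (C8, C9, C10 hydroxyls free; centres arranged as in the target) | C=C1C(=O)O[C@@H]2C[C@@H](C)/C=C\C(=O)[C@@](C)(O)[C@H](O)[C@@H](O)[C@@H]12 | intermediate
31 | CNP0223772.1: C8,C9-di-(E)-crotonate of 30; 4R,6R,7S,8S,9R,10S | C=C1C(=O)O[C@@H]2C[C@@H](C)/C=C\C(=O)[C@@](C)(O)[C@H](OC(=O)/C=C/C)[C@@H](OC(=O)/C=C/C)[C@@H]12 | target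

**Step count**

Total: 20 steps. Longest linear sequence: 15 steps (steps 1–5 and 11–20); the alkyne branch is steps 6–10.

**Steps most likely to fail**

Step 18. Ring closure may lose against intermolecular coupling, the cis-enone may isomerize or be reduced by divalent chromium during the long slow addition, or the flat C1 ketone may hold the chain in a fold that closes with the wrong topicity. The fallback sets out from 24 and runs the macro-allylation with C1 still a silyl-protected sp3 carbinol, making the ketone afterwards. Brief methanolysis (pyridinium p-toluenesulfonate, MeOH, −20 °C) removes only the primary silyl ether and gives the C6 alcohol F1. Dess–Martin oxidation gives the C6 aldehyde F2, which is closed with CrCl2 under the same high dilution to the macrocyclic lactone with C1 and C10 silyl ethers F3 (both C1 epimers are carried). Methanolysis of the secondary C1 ether then gives the macrocyclic C1 allylic alcohol F4, and Dess–Martin oxidation of F4 comes back to the route at 29.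

Step 3. The dioxolane oxygen is a weak donor, so the Grignard reagent may add without magnesium chelation and give poor or reversed facial selectivity at C10. The fallback sets out from acid chloride 3 and brings the two carbon groups to C10 in the reverse order. Coupling of 3 with tributyl(vinyl)stannane under Pd(PPh3)4 (zerovalent palladium, Stille-type acylation) gives the vinyl ketone F5. Addition of MeMgBr to F5 (MgBr2·OEt2, CH2Cl2, −78 °C) under the same facial preference that misdirected the vinyl addition now delivers the needed epimer, and the route is rejoined at 5.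

Step 16. The methanolysis may not discriminate between the secondary C1 and the tertiary C10 silyl ether, so that the C10 ether is lost or the C1 ether stays. The fallback sets out from 24 and gives up the C10 protection altogether. Aqueous HF in MeCN at 0 °C removes all three silyl groups and gives the open-chain triol F6 (pyridine-based fluoride reagents are avoided because pyridine would quaternize the allylic bromide). Buffered Dess–Martin oxidation touches only the C1 and C6 carbinols and gives the keto aldehyde with free C10 hydroxyl F7. CrCl2 closure, which tolerates a free tertiary hydroxyl, gives the macrocyclic acetonide with free C10 hydroxyl F8, and aqueous TFA on F8 rejoins the route at 30.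

**Further compounds**

F1 | step 18 | C6 alcohol with C1 and C10 triethylsilyl ethers, acetonide and (Z)-2-(bromomethyl)enoate (C1 epimers) | OCC[C@@H](C)/C=C\C(O[Si](CC)(CC)CC)[C@@](C)(O[Si](CC)(CC)CC)[C@@H]1OC(C)(C)O[C@H]1/C=C(\CBr)C(=O)OC
F2 | step 18 | C6 aldehyde with C1 and C10 triethylsilyl ethers (C1 epimers) | O=CC[C@@H](C)/C=C\C(O[Si](CC)(CC)CC)[C@@](C)(O[Si](CC)(CC)CC)[C@@H]1OC(C)(C)O[C@H]1/C=C(\CBr)C(=O)OC
F3 | step 18 | macrocyclic lactone with C1 and C10 triethylsilyl ethers and C8/C9 acetonide (C1 epimers) | C=C1C(=O)O[C@@H]2C[C@@H](C)/C=C\C(O[Si](CC)(CC)CC)[C@@](C)(O[Si](CC)(CC)CC)[C@H](OC(C)(C)O4)[C@@H]4[C@@H]12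
F4 | step 18 | macrocyclic C1 allylic alcohol with C10 triethylsilyl ether and C8/C9 acetonide (C1 epimers) | C=C1C(=O)O[C@@H]2C[C@@H](C)/C=C\C(O)[C@@](C)(O[Si](CC)(CC)CC)[C@H](OC(C)(C)O4)[C@@H]4[C@@H]12
F5 | step 3 | methyl (4R,5R)-2,2-dimethyl-5-(prop-2-enoyl)-1,3-dioxolane-4-carboxylate | C=CC(=O)[C@@H]1OC(C)(C)O[C@H]1C(=O)OC
F6 | step 16 | open-chain C1,C6,C10-triol with acetonide and (Z)-2-(bromomethyl)enoate (C1 epimers) | OCC[C@@H](C)/C=C\C(O)[C@@](C)(O)[C@@H]1OC(C)(C)O[C@H]1/C=C(\CBr)C(=O)OC
F7 | step 16 | open-chain keto aldehyde with free C10 hydroxyl | O=CC[C@@H](C)/C=C\C(=O)[C@@](C)(O)[C@@H]1OC(C)(C)O[C@H]1/C=C(\CBr)C(=O)OC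
F8 | step 16 | macrocyclic lactone with C8/C9 acetonide and free C10 hydroxyl | C=C1C(=O)O[C@@H]2C[C@@H](C)/C=C\C(=O)[C@@](C)(O)[C@H](OC(C)(C)O4)[C@@H]4[C@@H]12
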